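## Retrosynthesis

1. Prokinawan (11) comes from the (E)-trisubstituted alkene by disconnecting through cross-metathesis. The partners are a 6-allyl flavanone (9) and 2,6-dimethylhept-6-en-2-ol (3).
2. The 6-allyl group comes from an aromatic Claisen [3,3] rearrangement of the 5-O-allyl ether (8). This is the key step. Only C6 is free ortho to 5-O, because C4a carries the acyl group, so the rearrangement is regiospecific.
3. No ring is built. The flavanone and its (2S) centre come intact from (S)-eriodictyol (4), and no step touches C2. The 5-OH is chelated to C4=O, so 7-OH and the catechol can be silylated while 5-OH stays free for allylation.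
4. Fragment 3 comes in one step from a homoallyl Grignard and isobutylene oxide.

Assumptions: (2S)-eriodictyol and 4-bromo-2-methylbut-1-ene are commercially available. I assume the cross-metathesis gives an E:Z ratio of about 4:1, with the E isomer separable at the end.

## Route

**Step 1**
Reactants: 1 (4-bromo-2-methylbut-1-ene), 2 (isobutylene oxide)
Product: 3 (2,6-dimethylhept-6-en-2-ol)
Conditions: (i) Mg, THF, reflux; (ii) CuI (10 mol%), 2, THF, −20 °C to rt
Reagents that add atoms: none beyond the reactants
Why: The Cu-catalysed Grignard opens the epoxide by SN2 at the unhindered CH2 (Grignard–epoxide alkylation), giving the tertiary alcohol with three CH2 between the alkene and the carbinol. No stereocentre is formed.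

**Step 2**
Reactants: 4 ((2S)-eriodictyol), 5 (TIPSCl)
Product: 6 (7,3′,4′-tri-O-TIPS-eriodictyol, 5-OH free)
Conditions: TIPSCl (3.5 equiv), imidazole (6 equiv), DMF, rt, 16 h
Reagents that add atoms: TIPSCl, CC(C)[Si](Cl)(C(C)C)C(C)C
Why: The chelated 5-OH does not silylate, while 7-OH and the catechol do (chemoselective silyl protection). Only mild base is used, so C2 stays (S).

**Step 3**
Reactants: 6, 7 (allyl bromide)
Product: 8 (5-O-allyl-7,3′,4′-tri-O-TIPS-eriodictyol)
Conditions: allyl bromide (3 equiv), K2CO3 (3 equiv), DMF, 50 °C, 12 h
Reagents that add atoms: allyl bromide, C=CCBr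
Why: Williamson O-allylation of the only free phenol. The TIPS ethers survive, and the short, mild conditions avoid retro-oxa-Michael racemisation at C2.

**Step 4**
Reactants: 8
Product: 9 (6-allyl-5-hydroxy-7,3′,4′-tri-O-TIPS-eriodictyol)
Conditions: o-dichlorobenzene, 185 °C, sealed tube under Ar, 3 h
Reagents that add atoms: none
Why: Aromatic Claisen rearrangement ([3,3]-sigmatropic) through a chair-like transition state forms the C6–C bond. C6 is the only free ortho position, and tautomerisation restores the H-bonded 5-OH. There is no base, and C2 is not involved.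

**Step 5**
Reactants: 9, 3
Product: 10 ((E)-6-(7-hydroxy-3,7-dimethyloct-2-enyl) tri-O-TIPS flavanone)
Conditions: Hoveyda–Grubbs II (5 mol%), 1,4-benzoquinone (10 mol%), 3 (5 equiv), CH2Cl2, 40 °C, N2 sparge, 16 h
Reagents that add atoms: none beyond reactant 3
Why: Cross-metathesis of the terminal allylarene with the 1,1-disubstituted olefin releases ethylene and forms the trisubstituted alkene, with E favoured. Benzoquinone suppresses Ru–H isomerisation of the allylarene. C2 is unchanged.

**Step 6**
Reactants: 10
Product: 11 (prokinawan)
Conditions: TBAF (4 equiv), AcOH (4 equiv), THF, 0 °C to rt, 2 h; then prep-HPLC (or AgNO3–silica) to remove the Z isomer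
Reagents that add atoms: none (H from AcOH)
Why: Fluoride cleaves the Si–O bonds (phenolic silyl ether deprotection). AcOH buffering prevents base-induced ring opening and epimerisation at C2. The tertiary alcohol and the alkene are untouched.

## Checks

- Target match: the flavanone core is unchanged from 4. The chain is at C6, flanked by 5-OH and 7-OH. The alkene is E, with the methyl cis to the CH2Ar group. C2 is (S): the neighbour order C3, H, Ar, O with @@ is kept identical in every SMILES.
- Atom accounting: step 1 gives C5H9 + C4H8O + H = C9H18O. Steps 2 and 3 replace H by Si(iPr)3 and by allyl. Step 4 is an isomerisation. Step 5 gives 10 + C2H4. Step 6 replaces the three silyl groups by H.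
- Protecting groups: TIPS survives K2CO3, 185 °C and the Ru catalyst. The free 5-OH is chelated and tolerated by the catalyst. The tertiary alcohol needs no protection anywhere.
- Stereochemistry: the only stereocentre (C2) is carried from the starting material, and every step runs under mild or neutral conditions for it. The alkene geometry is set in step 5 and enriched in step 6.

## Compound list

1 | 4-bromo-2-methylbut-1-ene | C=C(C)CCBr | starting material
2 | isobutylene oxide | CC1(C)CO1 | starting material
3 | 2,6-dimethylhept-6-en-2-ol | C=C(C)CCCC(C)(C)O | intermediate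
4 | (2S)-eriodictyol | O=C1C[C@@H](c2ccc(O)c(O)c2)Oc2cc(O)cc(O)c12 | starting material
5 | triisopropylsilyl chloride | CC(C)[Si](Cl)(C(C)C)C(C)C | starting material
6 | 7,3′,4′-tri-O-TIPS-eriodictyol | O=C1C[C@@H](c2ccc(O[Si](C(C)C)(C(C)C)C(C)C)c(O[Si](C(C)C)(C(C)C)C(C)C)c2)Oc2cc(O[Si](C(C)C)(C(C)C)C(C)C)cc(O)c12 | intermediate
7 | allyl bromide | C=CCBr | starting material
8 | 5-O-allyl ether of 6 | O=C1C[C@@H](c2ccc(O[Si](C(C)C)(C(C)C)C(C)C)c(O[Si](C(C)C)(C(C)C)C(C)C)c2)Oc2cc(O[Si](C(C)C)(C(C)C)C(C)C)cc(OCC=C)c12 | intermediate
9 | 6-allyl-5-hydroxy tri-O-TIPS flavanone | O=C1C[C@@H](c2ccc(O[Si](C(C)C)(C(C)C)C(C)C)c(O[Si](C(C)C)(C(C)C)C(C)C)c2)Oc2cc(O[Si](C(C)C)(C(C)C)C(C)C)c(CC=C)c(O)c12 | intermediate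
10 | tri-O-TIPS prokinawan | C/C(=C\Cc1c(O[Si](C(C)C)(C(C)C)C(C)C)cc2c(c1O)C(=O)C[C@@H](c1ccc(O[Si](C(C)C)(C(C)C)C(C)C)c(O[Si](C(C)C)(C(C)C)C(C)C)c1)O2)CCCC(C)(C)O | intermediate
11 | prokinawan | C/C(=C\Cc1c(O)cc2c(c1O)C(=O)C[C@@H](c1ccc(O)c(O)c1)O2)CCCC(C)(C)O | target

## Totals

Total steps: 6. Longest linear sequence: 5 steps, from eriodictyol.

## Three steps most likely to fail

1. **Step 5 (cross-metathesis).** The E:Z ratio may be poor, or the allylarene may isomerise. Fallback: drop the metathesis and attach a pre-formed (E)-7-hydroxygeranyl unit made from geraniol. Use a regiocontrolled ortho C-alkylation (Lewis-acid or Pd-catalysed allylic C-alkylation) of the free-5-OH phenol 6, which fixes the alkene geometry before coupling.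
2. **Step 4 (Claisen at 185 °C).** It may racemise C2 or be slowed by the neighbouring OTIPS. Fallback: skip thermolysis. Make the 5-O-allyl carbonate and do a Pd(0)-catalysed decarboxylative ortho C-allylation at or near rt.
3. **Step 3 (5-O-allylation of the chelated phenol).** It may be incomplete, cleave the TIPS ethers, or racemise C2. Fallback: change the regiochemical handle. Brominate C8 (NBS) and allylate 7-OH instead. Carry out the Claisen to C6, which is now the only free ortho position, then remove the bromine by hydrogenolysis or by metal–halogen exchange and protonation.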